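The earlier runs and the new flask are calculated with made-up constants; scatter was added.

The target I wanted came from electrophile and nucleophile, each turn setting one acid free, and I had charged free base to take that acid up.

| flask | electrophile | nucleophile | free base | temperature | remark | time |
|---|---|---|---|---|---|---|
| north | 1.5 M | 1.95 M | 0.45 M | −20 °C | the very flask that is asked about, followed so far |  |
| west | 2.2 M | 1.95 M | 0.45 M | −20 °C | run made earlier |  |
| flask | 1.5 M | 1.95 M | 0.450 M | −20 °C |  | 3.0 d |

| run | time / h | target / % |
|---|---|---|
| north | 3.00 | 37.8 |
| north | 8.00 | 58.6 |
| north | 15.0 | 69.8 |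
| north | 25.0 | 74.8 |
| north | 40.0 | 78.4 |
| north | 50.0 | 79.2 |
| north | 60.0 | 79.2 |
| west | 0.333 | 6.9 |
| west | 1.00 | 17.1 |
| west | 1.50 | 22.0 |
| west | 2.50 | 30.5 |
| west | 4.00 | 39.7 |
| west | 5.00 | 42.5 |
| west | 6.00 | 45.2 |

(readings scatter by 0.5 percentage points)

- oak: at 3.0 d take out 90% of the acid set free then present, then wait 40 h
- cedar: at 3.0 d add free base, 100% of the amount charged, then wait 40 h
- birch: change nothing and wait 40 h more
- larch: at 3.0 d raise the temperature by 20 K, then wait 40 h

- additions leave the volume as it is
- the numbers in the tables scatter with a standard deviation of 0.5 percentage points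
- the earlier runs do not show what temperature does; that part of a forecast is a guess

- target, in percent of the electrophile first charged, at 3.0 d
- which option adds most target ("none" when 2 percentage points or less is all one gets) (oak / cedar / birch / larch / none)
- target present, in percent of the electrophile first charged, after oak
- target present, in percent of the electrophile first charged, after birch

The north run looked contradictory. It held 1.30 equivalents of nucleophile, more than the electrophile, yet target read 79.2% at 50.0 h and 79.2% at 60.0 h, with 20.8% of the electrophile not turned into target.

I reckoned that a turn costs one nucleophile and that its acid, once the free base is used up, costs a second. The charge then gave 80.0%. This stall fraction, the sum of nucleophile and free base in equivalents of electrophile divided by two, is, on this count, the share of electrophile that becomes target before free nucleophile reaches zero. On this count the nucleophile was the limiting reagent in the north run despite its excess.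

The gap to it in the north run read 10 percentage points at 15.0 h and 5.2 points at 25.0 h, so by these readings it fell to half in 10.0 h. From 40.0 h to 3.0 d lay 3.20 such half-lives, so I expected target near 80.0% and little from birch. Cedar moved the stall fraction to 95.0%, so I favoured it. I could not price oak, since the readings did not show how much acid stood free, and larch was a guess.

The forecast gave 79.7% now, 80% after birch and 95% after oak, and where I favoured cedar it chose oak, “reading the acid as the ~0.75 M held on nucleophile”.

The flask gave 80.1% at 3.0 d, 80.9% after birch and 81.1% after oak. Birch added 0.76 points, oak 0.99 points, cedar 11 points and larch, the best, 14 points.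

    electrophile + nucleophile → acid set free + target (k = 0.00180 M⁻¹ min⁻¹, Ea = 65.0 kJ mol⁻¹)
    nucleophile + acid set free ⇌ protonated nucleophile, settled at all times (K = 4200 M⁻¹, ΔH = −73.0 kJ mol⁻¹)
    acid set free + free base ⇌ salt of the base, settled at all times (K = 39000 M⁻¹, ΔH = −33.0 kJ mol⁻¹)
    2 electrophile → self-condensation product (k = 1.20 × 10⁻⁶ M⁻¹ min⁻¹, Ea = 69.0 kJ mol⁻¹)
    acid set free → by-product carried off (k = 1.60 × 10⁻⁴ min⁻¹, Ea = 82.0 kJ mol⁻¹)
    (constants at −20 °C)

At 72.0 h the electrophile's half-life by the step to target was 22 d, much longer than the 40 h of waiting. Oak's 90% acted on acid set free, which stood at 72.0 h at 0.949% of the electrophile charged, while 49.0% was held as protonated nucleophile. In a neighbour flask with 0.18 M of free base, the stall fraction gives 71.0%. That flask stood at 71.8% at 3.0 d.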